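At 2.0 h I had to say how much substrate the flask had used and where its pH stood.

| flask | substrate | acid | remark | time |
|---|---|---|---|---|
| north | 0.029 M | 0.171 mM | run made earlier |  |
| west | 0.11 M | 0.171 mM | run made earlier |  |
| east | 0.057 M | 0.26 mM | run made earlier |  |
| flask | 0.057 M | 0.171 mM |  | 2.0 h |

| run | time / min | substrate / % | target / % |
|---|---|---|---|
| north | 6.00 | 90.3 | 9.5 |
| north | 10.0 | 84.4 | 15.3 |
| north | 15.0 | 77.2 | 21.5 |
| north | 25.0 | 65.1 | 31.2 |
| north | 40.0 | 50.5 | 40.8 |
| north | 80.0 | 26.1 | 50.0 |
| west | 12.0 | 81.7 | 17.6 |
| west | 25.0 | 65.1 | 30.8 |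
| west | 40.0 | 50.7 | 40.7 |
| west | 50.0 | 42.4 | 45.7 |
| west | 60.0 | 35.8 | 47.8 |
| west | 80.0 | 25.5 | 49.6 |
| east | 15.0 | 69.7 | 27.7 |
| east | 30.0 | 48.8 | 44.5 |
| east | 40.0 | 38.7 | 50.0 |
| east | 60.0 | 23.7 | 56.0 |
| east | 80.0 | 14.9 | 55.4 |

(standard deviation of a reading: 0.3 percentage points)

- acid is the free proton; pH is minus the decimal logarithm of its molar concentration
- amounts and yields of weak acid count crystals too
- given per volume of solution although it is solid: crystals
- on the list of suspects stand: substrate + acid -> weak acid + acid + target; substrate -> weak acid + target; weak acid <-> conjugate base + acid; crystals <-> weak acid; target -> over-reaction product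

- part of the substrate that has reacted at 2.0 h
- pH of the solution at 2.0 h

I kept books on the substrate, the limiting reagent. The first entry is what remains. The logarithm of charge over remainder, divided by time, gave 0.0171 min⁻¹ for the north run and 0.0170 min⁻¹ for the west run at 40.0 min, nearly equal although they were charged with 0.029 M and 0.11 M. I took their mean, 0.0170 min⁻¹, as my reading of the pseudo-first-order constant at this acid: the part remaining is exp(−constant × time). The east run, with more acid, fell faster at 0.0237 min⁻¹.

The flask has the acid of north and west, so I booked 13.0% remaining and 87.0% reacted.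

The second entry is what the reacted part became. I counted one mole of target and one of weak acid for each mole reacted, so I booked 0.0496 M of weak acid for the flask, crystals included, against 0.171 mM of acid. By the same count the west run had made 0.0819 M by 80.0 min, with its constant read there at 0.0171 min⁻¹, so I held the acid of the flask at its charge, and the pH with it.

The third entry is target's onward loss: at its last reading the west run held 49.6% target, and 24.9% had gone past it.

The forecast said 87.1% and pH 3.77, reading that “new product simply crystallises”.

The flask gave 87.0% and pH 3.77. Its books closed at 13.0% substrate, 45.9% target and 41.2% over-reaction product, and the step into that last entry makes no difference to the part reacted. At 1.00 h the constant gives 63.9% used, and the flask stood at 64.0%.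

    substrate + acid → weak acid + acid + target (k = 73.9 L mol⁻¹ min⁻¹)
    substrate → weak acid + target (k = 0.00439 min⁻¹)
    weak acid ⇌ conjugate base + acid, settled at all times (K = 5.00 × 10⁻¹⁰ M)
    crystals ⇌ weak acid, rate k4*(cs4 - [weak acid]) while solid is left; crystals form when [weak acid] > cs4 (solubility = 3.50 mM, k = 0.428 min⁻¹)
    target → over-reaction product (k = 0.00858 min⁻¹)

For a neighbour flask with 2.9 × 10⁻⁴ M of acid, otherwise charged alike and taken to the same time, the line through the two acid levels gives a constant of 0.0260 min⁻¹, so 4.42% of the substrate remaining. That neighbour flask held 4.51% of its substrate.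

(All runs are calculated on assumed constants, and the scatter is random.)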